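## The problem

Hansforester J (22) is an open-chain tetramer. Ring A (a 5-substituted resorcinol), unit B (a 3-oxybutanoyl group), ring C (a 2,4-dihydroxy-6-alkylbenzoyl group) and unit D (a terminal 3-hydroxybutanoyl group) are joined head to tail by three ester bonds through two (R)-2-oxypropyl arms. No ring exists apart from the two arenes, so the task is chain assembly and keeping several hydroxyl and acyl functions apart. The four stereocenters are all R-configured methyl carbinols: the arm carbons of rings A and C and C3 of units B and D. Each is separated from the next by an ester and at least four bonds, so none can steer another and each must be bought or set by a reagent. The benzoate carbonyl of ring C lies between an oxygen substituent and the arm and is a poor acyl donor, and the alcohol it must join is a β-hydroxy ester. Three things will not survive rough treatment: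
- the β-acyloxy esters of units B and D, which eliminate under base;
- the ring C carboxyl together with the carbinol on its ortho arm, which close to a six-membered lactone whenever the carbinol is free beside a displaceable ester;
- the free resorcinols, which are best kept as benzyl ethers until a neutral hydrogenolysis at the end.

The feature that opens the plan is unit D. Its O–C(=O)–CH2–CH(OH)–CH3 string is the arm oxygen of ring C, one carbon monoxide (the acyl carbon) and (R)-propylene oxide (the CH2–CH(OH)–CH3 part). The ArCH2–CH(O)–CH3 arms of rings A and C are the same epoxide opened by an aryl nucleophile, so one C3 building block can supply three of the four stereocenters.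

## Retrosynthesis

**22 to 20.** The four phenolic O–benzyl bonds and the O–silyl bond at unit D are cut, leading from 22 through tetrabenzyl ether 21 to the fully masked tetramer 20. Benzyl ethers are preferred on the phenols because they withstand organometallic, carbonylation and Mitsunobu conditions and fall to neutral hydrogenolysis. None of the three esters is touched there, since their alkyl C–O bonds are homobenzylic or aliphatic. The silyl ether at unit D is there only so that the fragment union sees a single hydroxyl. It is removed with buffered fluoride before the hydrogenolysis, so the last step is a clean, neutral one.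

**20 to 15 and 19.** Of the three ester bonds of 20 the central one, between ring C and unit B, is cut. This divides the molecule into two halves of similar size, acid 15 and alcohol 19, which both descend from one arylpropanol. The bond broken is the alkyl–oxygen bond at C3 of unit B, not the acyl–oxygen bond. The crowded carboxyl of 15 is a poor electrophile but a good Mitsunobu nucleophile, because its carboxylate oxygens lie outside the shielded zone. The price is that 19 must carry the (S)-carbinol, which inversion turns into the (R)-center of unit B. The forward step must displace cleanly and must not eliminate the activated β-hydroxy ester.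

**15 to 12.** Acid 15 is traced through tert-butyl ester 13 to hydroxy ester 12 by two protecting-group operations: silylation of the unit D hydroxyl and cleavage of the tert-butyl–oxygen bond. The ester is removed through trimethylsilyl ester 14 with a silyl triflate and a hindered base. This pair leaves silyl ethers, benzyl ethers and secondary alkyl esters alone, so fluoride, hydroxide and hydrogen are all avoided here.

**12 to 10, 3 and 11 (key disconnection).** Unit D of 12 is removed by cutting two bonds: the acyl carbon–oxygen bond to the arm of ring C and the acyl carbon–CH2 bond. This leaves carbinol 10, carbon monoxide 11 and (R)-propylene oxide 3.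
- The neighbouring cut, a conventional acylation of 10 with a separately protected four-carbon hydroxy acid, is safe. It costs a second chiral building block, two steps to prepare it and a coupling reagent.
- The carbonylative cut uses the epoxide the route already holds, wastes no atom and delivers unit D with the correct configuration and a free hydroxyl.
- The forward reaction must do with a secondary carbinol in measured amount what epoxide alkoxycarbonylation does in neat methanol. It is therefore placed on monomer 10, which can be used in excess and recovered, and not on a late coupled intermediate.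
- The ester of 10 must be one that the free carbinol cannot displace under warm, proton-shuttling conditions. A primary ester such as a 2-(trimethylsilyl)ethyl ester would risk lactonization onto the ortho arm. The tert-butyl ester is both too hindered and too poor a leaving group.

**10 to 5.** Carbinol 10 is simplified by cutting the bond between ring C and its carboxyl carbon. Ester 9 arises from aryllithium 8 and Boc2O, 8 from bromide 7, and 7 from silyl ether 6 by bromination. A formylation, oxidation and esterification sequence would reach the same ester in one more step; bromination and metalation install the tert-butyl ester directly. The bromination must choose the position ortho to the arm and para to a benzyloxy group over the position flanked by two benzyloxy groups. The silyl ether of 6, made from arylpropanol 5, must survive NBS and n-BuLi and then leave without an alkoxide being formed.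

**19 to 5 and 16.** The (S)-carbinol of 19 is traced to the ketone of acetoacetate 18 (C–H bond at C3), and 18 to arylpropanol 5 and dioxinone 16 (acyl–oxygen bond, through acetylketene 17). This replaces a four-step sequence from a hydroxybutanoate building block (protection, saponification, coupling, deprotection) by two steps. The asymmetric hydrogenation must impose the S configuration by catalyst control alone, since the arm center is too remote to help or harm.

**5 to 1 and 3.** Arylpropanol 5, common to both halves, is cut at the aryl–CH2 bond into Grignard reagent 4 (from dibenzyl ether 2) and epoxide 3. Ether 2 comes from 5-bromoresorcinol 1 by cutting two O–benzyl bonds. The forward opening must occur at the CH2 terminus of 3 so that the stereocenter is carried over untouched.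

## Roads not taken

**Alternative 1: carboxylate-directed C–H alkylation with the epoxide.**
- Cut: the bond between ring C and the CH2 of its arm, together with the lactone C–O bond.
- Forward step: 2,4-bis(benzyloxy)benzoic acid A2 is treated with Pd(OAc)2 (divalent palladium) and an N-acetyl amino acid ligand. The carboxylate directs palladation to the only free ortho C–H, the aryl–palladium bond opens 3 at CH2, and the alkoxide closes onto the carboxyl to give lactone A1.
- Merits: one step from a cheap acid gives the whole carbon skeleton of ring C with the arm configuration taken from 3. There is no halogenation or metalation, and the reaction type is established for simple benzoic acids.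
- Weak points: A1 ties together the carbinol and the carboxyl, which the target needs in two different esters. Opening gives a hydroxy carboxylate that recloses on acidification or on any activation of the carboxyl. Keeping it open means alkylating the carboxylate, which gives the primary esters that relactonize most easily. Unit D is not addressed and would still need a protected four-carbon acid and an acylation.
- Comparison: for the ring C skeleton this road is clearly shorter than steps 3 to 6 here and rests on firmer ground. The chosen plan sets against it an open-chain hydroxy ester (10) with a lactonization-proof ester, unit D made from 3 and 11 with no further building block, and the use of 5 for both arenes.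

**Alternative 2: twofold ynoate Diels–Alder reaction building both arenes last.**
- Cut: two ring bonds in each arene, between the alkyne carbons and the diene termini.
- Forward step: acyclic diynoate tetraester A4 is heated with an excess of bis(silyloxy)diene A5. Each cycloaddition is followed by cycloreversion with loss of the gem-dimethyl bridge, and desilylating work-up gives bis-resorcylate A3.
- Merits: all three ester bonds are made in the aliphatic series, where the future ring C carboxyl is an unhindered ynoic acid, so the hindered-benzoate problem disappears. The regiochemistry is electronically matched and the phenols arrive free.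
- Weak points: ring A arrives in A3 with a carboxyl the target lacks, so debenzylation and a selective decarboxylation must follow on a molecule with three elimination-prone esters. 3-Alkyl ynoates are sluggish dienophiles and the fragmentation needs high temperature, where the homopropargylic and β-acyloxy esters of A4 can eliminate. Two such events in one precious molecule multiply the losses. The assembly of A4 is no shorter than the fragment syntheses here.
- Comparison: this road is better at the ring C to unit B ester. The chosen plan sets against it arenes that are bought and not built, no surplus carboxyl to remove, and no step above 130 °C after the ester bonds exist.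

**Alternative 3: acylketene capture and biomimetic folding of ring C.**
- Cut: the benzoate acyl–oxygen bond and the ring C bond between the carboxyl-bearing and arm-bearing carbons.
- Forward step: heating diketo-dioxinone A7 with alcohol A8 (the 3R epimer of 19) causes cycloreversion to an acylketene, which the carbinol of A8 traps. Base and then acid close and aromatize ring C to give triester A6.
- Merits: the crowded benzoate is formed before it is crowded. Capture occurs with retention, so unit B can come from the (R)-hydroxybutanoate pool. The resorcinol emerges unprotected, and the reaction type is well established for resorcylates.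
- Weak points: A7 needs several steps of dioxinone enolate chemistry and carries a β-silyloxy ketone that can eliminate under the aromatization base. The β-acyloxy ester of unit B must survive that base while attached to a polycarbonyl acyl group that is a good leaving group. After desilylation of A6, unit D must still be attached from a separate protected acid in the presence of two free phenols.
- Comparison: for the ring C to unit B ester this road is better than a Mitsunobu reaction on a β-hydroxy ester. The chosen plan sets against it shorter fragment syntheses from the common arylpropanol 5, robust non-enolizable intermediates, and unit D at no cost in building blocks.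

Key step: step 7

Remark on the chemistry: carbon monoxide is treated as a numbered reactant (11) because it supplies a skeletal carbon, and the excess of 10 used in step 7 is meant to be recovered and recycled.

## Route

Step 1
Reactants: 1 5-bromoresorcinol
Product: 2 1,3-bis(benzyloxy)-5-bromobenzene
Conditions: BnBr (2.3 equiv), K2CO3, DMF, rt to 50 °C
Reagents that add atoms: benzyl bromide, BrCc1ccccc1
Why: Williamson ether synthesis on both phenols; the aryl bromide is inert under these conditions.

Step 2
Reactants: 2 1,3-bis(benzyloxy)-5-bromobenzene; 3 (R)-propylene oxide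
Product: 5 (2R)-1-[3,5-bis(benzyloxy)phenyl]propan-2-ol, via aryl Grignard reagent 4 (not isolated)
Conditions: Mg, THF, 40 °C; then CuI (10 mol %), 3 (1.3 equiv), −30 to 0 °C; aq. NH4Cl
Reagents that add atoms: none
Why: Grignard formation followed by CuI-catalysed (monovalent copper) SN2 opening of the terminal epoxide at its CH2 carbon. The stereocenter of 3 is not touched, so the arm carbinol is R.

Step 3
Reactants: 5 (2R)-1-[3,5-bis(benzyloxy)phenyl]propan-2-ol
Product: 6 {[(2R)-1-[3,5-bis(benzyloxy)phenyl]propan-2-yl]oxy}(tert-butyl)dimethylsilane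
Conditions: TBSCl, imidazole, DMF, rt
Reagents that add atoms: tert-butyldimethylsilyl chloride, CC(C)(C)[Si](C)(C)Cl
Why: Standard silylation of a secondary alcohol; the silyl ether withstands NBS and n-BuLi in the next two steps.

Step 4
Reactants: 6 {[(2R)-1-[3,5-bis(benzyloxy)phenyl]propan-2-yl]oxy}(tert-butyl)dimethylsilane
Product: 7 {[(2R)-1-[3,5-bis(benzyloxy)-2-bromophenyl]propan-2-yl]oxy}(tert-butyl)dimethylsilane
Conditions: NBS (1.0 equiv), MeCN, 0 °C, dark
Reagents that add atoms: N-bromosuccinimide, O=C1CCC(=O)N1Br
Why: Electrophilic aromatic bromination of a 3,5-dialkoxyalkylbenzene, which should occur para to one benzyloxy group and ortho to the arm, not at the position flanked by two benzyloxy groups; one equivalent in a polar solvent limits dibromination and side-chain bromination.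

Step 5
Reactants: 7 {[(2R)-1-[3,5-bis(benzyloxy)-2-bromophenyl]propan-2-yl]oxy}(tert-butyl)dimethylsilane
Product: 9 tert-butyl 2,4-bis(benzyloxy)-6-[(2R)-2-{[tert-butyl(dimethyl)silyl]oxy}propyl]benzoate, via aryllithium 8 (not isolated)
Conditions: n-BuLi (1.1 equiv), THF, −78 °C; then Boc2O (2 equiv), −78 °C to rt
Reagents that add atoms: di-tert-butyl dicarbonate, CC(C)(C)OC(=O)OC(=O)OC(C)(C)C
Why: Bromine–lithium exchange followed by acylation of the aryllithium with Boc2O gives the tert-butyl ester in one operation; the bulky, poorly electrophilic ester should not take up a second aryllithium.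

Step 6
Reactants: 9 tert-butyl 2,4-bis(benzyloxy)-6-[(2R)-2-{[tert-butyl(dimethyl)silyl]oxy}propyl]benzoate
Product: 10 tert-butyl 2,4-bis(benzyloxy)-6-[(2R)-2-hydroxypropyl]benzoate
Conditions: HF·pyridine, pyridine, THF, 0 °C to rt
Reagents that add atoms: none
Why: Buffered fluoride desilylation releases the carbinol without forming an alkoxide, so lactonization onto the ortho ester has no opening; the tert-butyl ester and benzyl ethers are inert.

Step 7
Reactants: 10 tert-butyl 2,4-bis(benzyloxy)-6-[(2R)-2-hydroxypropyl]benzoate; 3 (R)-propylene oxide; 11 carbon monoxide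
Product: 12 tert-butyl 2,4-bis(benzyloxy)-6-[(2R)-2-{[(3R)-3-hydroxybutanoyl]oxy}propyl]benzoate
Conditions: Co2(CO)8 (5 mol %), 3-hydroxypyridine (10 mol %), CO (60 bar), THF (about 1 M in 10), 60 °C; 10 (3 equiv), 3 (1 equiv); excess 10 recovered
Reagents that add atoms: none
Why: Proposed new method: the tetracarbonylcobaltate anion (cobalt in the minus-one oxidation state), formed from Co2(CO)8 and 3-hydroxypyridine, should open the hydrogen-bond-activated epoxide 3 at its CH2 terminus by SN2 attack, CO insertion should give a 3-hydroxybutanoylcobalt species, and the carbinol of 10, with 3-hydroxypyridine as proton shuttle, should cleave it to ester 12 and regenerate HCo(CO)4. The closest known reaction type is the methoxycarbonylation of enantiopure terminal epoxides with the same catalyst pair in methanol, which keeps the configuration; new here is a secondary carbinol used as a measured reagent and not as the solvent. No ring is closed and no stereocenter is created: the unit D center comes from 3 and is untouched because attack occurs at the unsubstituted carbon, and the arm center of 10 takes no part. The step needs regioselective attack at CH2, which the SN2 character of the cobaltate secures. It also needs capture of the acylcobalt by 10 and not by the hydroxyl of 12 or by its own β-hydroxyl, which a threefold excess of 10 at high concentration with 3 as limiting component should secure, helped by the lower nucleophilicity of the ester-bearing hydroxyl of 12. The hydroxy ester motif must survive, which the tert-butyl ester secures because the neighbouring carbinol cannot displace it. Benzyl ethers offer nothing for the cobalt hydride to attack in the absence of hydrogen.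

Step 8
Reactants: 12 tert-butyl 2,4-bis(benzyloxy)-6-[(2R)-2-{[(3R)-3-hydroxybutanoyl]oxy}propyl]benzoate
Product: 13 tert-butyl 2,4-bis(benzyloxy)-6-[(2R)-2-{[(3R)-3-{[tert-butyl(dimethyl)silyl]oxy}butanoyl]oxy}propyl]benzoate
Conditions: TBSCl, imidazole, DMF, rt
Reagents that add atoms: tert-butyldimethylsilyl chloride, CC(C)(C)[Si](C)(C)Cl
Why: Silylation of a β-hydroxy ester under weakly basic conditions, which should cause neither retro-aldol cleavage nor elimination.

Step 9
Reactants: 13 tert-butyl 2,4-bis(benzyloxy)-6-[(2R)-2-{[(3R)-3-{[tert-butyl(dimethyl)silyl]oxy}butanoyl]oxy}propyl]benzoate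
Product: 15 2,4-bis(benzyloxy)-6-[(2R)-2-{[(3R)-3-{[tert-butyl(dimethyl)silyl]oxy}butanoyl]oxy}propyl]benzoic acid, via trimethylsilyl ester 14 (not isolated)
Conditions: TMSOTf (3 equiv), 2,6-lutidine (4.5 equiv), CH2Cl2, 0 °C to rt; then aqueous buffer, pH 5
Reagents that add atoms: none
Why: Silyl triflate-mediated cleavage of a tert-butyl ester: silylation of the carbonyl oxygen and loss of the tert-butyl cation as isobutene give the silyl ester, which hydrolyses on work-up. The hindered base keeps the medium non-acidic, so the silyl ether, the benzyl ethers and the secondary alkyl ester, none of which can ionize, should remain.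

Step 10
Reactants: 5 (2R)-1-[3,5-bis(benzyloxy)phenyl]propan-2-ol; 16 2,2,6-trimethyl-4H-1,3-dioxin-4-one
Product: 18 (2R)-1-[3,5-bis(benzyloxy)phenyl]propan-2-yl 3-oxobutanoate, via acetylketene 17 (not isolated)
Conditions: 16 (1.5 equiv), xylene, 130 °C, acetone distilled off
Reagents that add atoms: none
Why: Thermal cycloreversion of the dioxinone to acetylketene and its capture by the secondary alcohol is a neutral, reagent-free acetoacetylation.

Step 11
Reactants: 18 (2R)-1-[3,5-bis(benzyloxy)phenyl]propan-2-yl 3-oxobutanoate
Product: 19 (2R)-1-[3,5-bis(benzyloxy)phenyl]propan-2-yl (3S)-3-hydroxybutanoate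
Conditions: H2 (50 bar), RuCl2[(S)-BINAP] (0.5 mol %), MeOH/CH2Cl2, 50 °C
Reagents that add atoms: none
Why: Noyori asymmetric hydrogenation of a β-keto ester; the (S)-BINAP ligand on divalent ruthenium should set the S carbinol by catalyst control, unaffected by the remote arm center. This catalyst does not hydrogenolyse aryl benzyl ethers.

Step 12
Reactants: 15 2,4-bis(benzyloxy)-6-[(2R)-2-{[(3R)-3-{[tert-butyl(dimethyl)silyl]oxy}butanoyl]oxy}propyl]benzoic acid; 19 (2R)-1-[3,5-bis(benzyloxy)phenyl]propan-2-yl (3S)-3-hydroxybutanoate
Product: 20 (2R)-4-{[(2R)-1-[3,5-bis(benzyloxy)phenyl]propan-2-yl]oxy}-4-oxobutan-2-yl 2,4-bis(benzyloxy)-6-[(2R)-2-{[(3R)-3-{[tert-butyl(dimethyl)silyl]oxy}butanoyl]oxy}propyl]benzoate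
Conditions: PPh3 (2 equiv), DIAD (2 equiv), toluene, 0 °C to rt
Reagents that add atoms: none
Why: Mitsunobu esterification: the alkoxyphosphonium ion of 19 is displaced by the carboxylate of 15 with inversion, turning the S carbinol into the R center of unit B. The crowded acid reacts through its unhindered oxygen, which is why this mode is standard for 2,6-disubstituted benzoic acids.

Step 13
Reactants: 20 (2R)-4-{[(2R)-1-[3,5-bis(benzyloxy)phenyl]propan-2-yl]oxy}-4-oxobutan-2-yl 2,4-bis(benzyloxy)-6-[(2R)-2-{[(3R)-3-{[tert-butyl(dimethyl)silyl]oxy}butanoyl]oxy}propyl]benzoate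
Product: 21 (2R)-4-{[(2R)-1-[3,5-bis(benzyloxy)phenyl]propan-2-yl]oxy}-4-oxobutan-2-yl 2,4-bis(benzyloxy)-6-[(2R)-2-{[(3R)-3-hydroxybutanoyl]oxy}propyl]benzoate
Conditions: HF·pyridine, pyridine, THF, 0 °C to rt
Reagents that add atoms: none
Why: Buffered fluoride cleavage of a secondary silyl ether; the medium is not basic, so the β-acyloxy esters should neither eliminate nor migrate.

Step 14
Reactants: 21 (2R)-4-{[(2R)-1-[3,5-bis(benzyloxy)phenyl]propan-2-yl]oxy}-4-oxobutan-2-yl 2,4-bis(benzyloxy)-6-[(2R)-2-{[(3R)-3-hydroxybutanoyl]oxy}propyl]benzoate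
Product: 22 Hansforester J [(2R)-4-{[(2R)-1-(3,5-dihydroxyphenyl)propan-2-yl]oxy}-4-oxobutan-2-yl 2,4-dihydroxy-6-[(2R)-2-{[(3R)-3-hydroxybutanoyl]oxy}propyl]benzoate]
Conditions: H2 (1 atm), Pd/C (10 wt %), EtOAc/MeOH, rt
Reagents that add atoms: none
Why: Hydrogenolysis of the four aryl benzyl ethers over zerovalent palladium on carbon; the ester C–O bonds are homobenzylic or aliphatic and should remain, and the neutral medium spares the β-acyloxy esters.

## Compound list

1 | 5-bromoresorcinol | Oc1cc(O)cc(Br)c1 | starting material
2 | 1,3-bis(benzyloxy)-5-bromobenzene | Brc1cc(OCc2ccccc2)cc(OCc2ccccc2)c1 | intermediate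
3 | (R)-propylene oxide | C[C@@H]1CO1 | starting material
4 | [3,5-bis(benzyloxy)phenyl]magnesium bromide | Br[Mg]c1cc(OCc2ccccc2)cc(OCc2ccccc2)c1 | intermediate
5 | (2R)-1-[3,5-bis(benzyloxy)phenyl]propan-2-ol | C[C@@H](O)Cc1cc(OCc2ccccc2)cc(OCc2ccccc2)c1 | intermediate
6 | {[(2R)-1-[3,5-bis(benzyloxy)phenyl]propan-2-yl]oxy}(tert-butyl)dimethylsilane | C[C@@H](O[Si](C)(C)C(C)(C)C)Cc1cc(OCc2ccccc2)cc(OCc2ccccc2)c1 | intermediate
7 | {[(2R)-1-[3,5-bis(benzyloxy)-2-bromophenyl]propan-2-yl]oxy}(tert-butyl)dimethylsilane | C[C@@H](O[Si](C)(C)C(C)(C)C)Cc1cc(OCc2ccccc2)cc(OCc2ccccc2)c1Br | intermediate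
8 | {2,4-bis(benzyloxy)-6-[(2R)-2-{[tert-butyl(dimethyl)silyl]oxy}propyl]phenyl}lithium | C[C@@H](O[Si](C)(C)C(C)(C)C)Cc1cc(OCc2ccccc2)cc(OCc2ccccc2)c1[Li] | intermediate
9 | tert-butyl 2,4-bis(benzyloxy)-6-[(2R)-2-{[tert-butyl(dimethyl)silyl]oxy}propyl]benzoate | C[C@@H](O[Si](C)(C)C(C)(C)C)Cc1cc(OCc2ccccc2)cc(OCc2ccccc2)c1C(=O)OC(C)(C)C | intermediate
10 | tert-butyl 2,4-bis(benzyloxy)-6-[(2R)-2-hydroxypropyl]benzoate | C[C@@H](O)Cc1cc(OCc2ccccc2)cc(OCc2ccccc2)c1C(=O)OC(C)(C)C | intermediate
11 | carbon monoxide | [C-]#[O+] | starting material
12 | tert-butyl 2,4-bis(benzyloxy)-6-[(2R)-2-{[(3R)-3-hydroxybutanoyl]oxy}propyl]benzoate | C[C@@H](O)CC(=O)O[C@H](C)Cc1cc(OCc2ccccc2)cc(OCc2ccccc2)c1C(=O)OC(C)(C)C | intermediate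
13 | tert-butyl 2,4-bis(benzyloxy)-6-[(2R)-2-{[(3R)-3-{[tert-butyl(dimethyl)silyl]oxy}butanoyl]oxy}propyl]benzoate | C[C@@H](O[Si](C)(C)C(C)(C)C)CC(=O)O[C@H](C)Cc1cc(OCc2ccccc2)cc(OCc2ccccc2)c1C(=O)OC(C)(C)C | intermediate
14 | trimethylsilyl 2,4-bis(benzyloxy)-6-[(2R)-2-{[(3R)-3-{[tert-butyl(dimethyl)silyl]oxy}butanoyl]oxy}propyl]benzoate | C[C@@H](O[Si](C)(C)C(C)(C)C)CC(=O)O[C@H](C)Cc1cc(OCc2ccccc2)cc(OCc2ccccc2)c1C(=O)O[Si](C)(C)C | intermediate
15 | 2,4-bis(benzyloxy)-6-[(2R)-2-{[(3R)-3-{[tert-butyl(dimethyl)silyl]oxy}butanoyl]oxy}propyl]benzoic acid | C[C@@H](O[Si](C)(C)C(C)(C)C)CC(=O)O[C@H](C)Cc1cc(OCc2ccccc2)cc(OCc2ccccc2)c1C(=O)O | intermediate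
16 | 2,2,6-trimethyl-4H-1,3-dioxin-4-one | CC1=CC(=O)OC(C)(C)O1 | starting material
17 | acetylketene | CC(=O)C=C=O | intermediate
18 | (2R)-1-[3,5-bis(benzyloxy)phenyl]propan-2-yl 3-oxobutanoate | CC(=O)CC(=O)O[C@H](C)Cc1cc(OCc2ccccc2)cc(OCc2ccccc2)c1 | intermediate
19 | (2R)-1-[3,5-bis(benzyloxy)phenyl]propan-2-yl (3S)-3-hydroxybutanoate | C[C@H](O)CC(=O)O[C@H](C)Cc1cc(OCc2ccccc2)cc(OCc2ccccc2)c1 | intermediate
20 | (2R)-4-{[(2R)-1-[3,5-bis(benzyloxy)phenyl]propan-2-yl]oxy}-4-oxobutan-2-yl 2,4-bis(benzyloxy)-6-[(2R)-2-{[(3R)-3-{[tert-butyl(dimethyl)silyl]oxy}butanoyl]oxy}propyl]benzoate | C[C@H](Cc1cc(OCc2ccccc2)cc(OCc2ccccc2)c1)OC(=O)C[C@@H](C)OC(=O)c1c(OCc2ccccc2)cc(OCc2ccccc2)cc1C[C@@H](C)OC(=O)C[C@@H](C)O[Si](C)(C)C(C)(C)C | intermediate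
21 | (2R)-4-{[(2R)-1-[3,5-bis(benzyloxy)phenyl]propan-2-yl]oxy}-4-oxobutan-2-yl 2,4-bis(benzyloxy)-6-[(2R)-2-{[(3R)-3-hydroxybutanoyl]oxy}propyl]benzoate | C[C@H](Cc1cc(OCc2ccccc2)cc(OCc2ccccc2)c1)OC(=O)C[C@@H](C)OC(=O)c1c(OCc2ccccc2)cc(OCc2ccccc2)cc1C[C@@H](C)OC(=O)C[C@@H](C)O | intermediate
22 | Hansforester J | C[C@H](Cc1cc(O)cc(O)c1)OC(=O)C[C@@H](C)OC(=O)c1c(O)cc(O)cc1C[C@@H](C)OC(=O)C[C@@H](C)O | target

## Step count and least certain steps

Total step count: 14. Longest linear sequence: 12 steps (steps 1 to 9 and 12 to 14, from 1); steps 10 and 11 form the short branch from 5.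

**Step 7 (key step, proposed new method).**
- What may go wrong: chain growth by repeated epoxide and CO insertion at the newly formed hydroxyl; closure of the acylcobalt intermediate onto its own β-hydroxyl to the four-membered lactone, followed by polymerization; slow alcoholysis of the acylcobalt by a hindered secondary carbinol, giving the catalyst time to isomerize the epoxide to a ketone.
- Why: all three compete on near-equal terms once the alcohol is no longer the solvent.
- Fallback (known chemistry, from 10 back to 13): commercial methyl (R)-3-hydroxybutanoate (COC(=O)C[C@@H](C)O) is silylated (TBSCl, imidazole) to methyl (3R)-3-{[tert-butyl(dimethyl)silyl]oxy}butanoate F1. Saponification (LiOH, THF/H2O) gives (3R)-3-{[tert-butyl(dimethyl)silyl]oxy}butanoic acid F2. Carbodiimide esterification of F2 with 10 (EDC·HCl, DMAP, CH2Cl2) gives 13 directly, so step 8 falls away.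

**Step 12 (Mitsunobu union).**
- What may go wrong: β-elimination of the activated carbinol of 19 in place of substitution, and partial retention through an acyloxyphosphonium pathway, which would erode the configuration of unit B.
- Why: the carbinol is flanked by acidic α-protons and the nucleophile is bulky.
- Fallback (acyl activation with retention, from 18 and 15 back to 20): hydrogenation of 18 with RuCl2[(R)-BINAP] gives (2R)-1-[3,5-bis(benzyloxy)phenyl]propan-2-yl (3R)-3-hydroxybutanoate F3. Acid 15 is converted under neutral conditions with 1-chloro-N,N,2-trimethylprop-1-en-1-amine into 2,4-bis(benzyloxy)-6-[(2R)-2-{[(3R)-3-{[tert-butyl(dimethyl)silyl]oxy}butanoyl]oxy}propyl]benzoyl chloride F4. F4 acylates F3 (pyridine, DMAP, CH2Cl2) to give 20.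

**Step 9 (ester cleavage).**
- What may go wrong: incomplete ionization of the twisted, crowded tert-butyl benzoate, or concurrent loss of the benzyl ether ortho to the carboxyl through chelation of the silyl triflate.
- Fallback (unit D carried as a benzyl ether so that a protic acid can be used and no silyl ether needs to survive, from 12 back to 22):
  - benzylation of 12 (BnBr, Ag2O, CH2Cl2) gives tert-butyl 2,4-bis(benzyloxy)-6-[(2R)-2-{[(3R)-3-(benzyloxy)butanoyl]oxy}propyl]benzoate F5;
  - acidolysis (TFA, CH2Cl2, 0 °C) gives 2,4-bis(benzyloxy)-6-[(2R)-2-{[(3R)-3-(benzyloxy)butanoyl]oxy}propyl]benzoic acid F6;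
  - Mitsunobu reaction of F6 with 19 gives (2R)-4-{[(2R)-1-[3,5-bis(benzyloxy)phenyl]propan-2-yl]oxy}-4-oxobutan-2-yl 2,4-bis(benzyloxy)-6-[(2R)-2-{[(3R)-3-(benzyloxy)butanoyl]oxy}propyl]benzoate F7;
  - hydrogenolysis of all five benzyl ethers of F7 (H2, Pd/C) gives 22.

**Step 5 (metalation and carboxylation).**
- What may go wrong: protonation of the hindered aryllithium before acylation (for example by proton transfer from a benzylic ether position) or sluggish attack on the bulky dicarbonate, either of which returns debrominated material.
- Fallback (electrophilic formylation in place of halogen–metal exchange, from 5 back to 10):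
  - acetylation of 5 (Ac2O, pyridine) gives (2R)-1-[3,5-bis(benzyloxy)phenyl]propan-2-yl acetate F8;
  - Vilsmeier formylation (POCl3, DMF) gives (2R)-1-[3,5-bis(benzyloxy)-2-formylphenyl]propan-2-yl acetate F9;
  - Pinnick oxidation (NaClO2, NaH2PO4, 2-methyl-2-butene) gives 2-[(2R)-2-(acetyloxy)propyl]-4,6-bis(benzyloxy)benzoic acid F10;
  - O-alkylation with N,N-dimethylformamide di-tert-butyl acetal (toluene, 80 °C) gives tert-butyl 2-[(2R)-2-(acetyloxy)propyl]-4,6-bis(benzyloxy)benzoate F11;
  - methanolysis of the acetate (K2CO3, MeOH, rt) gives 10.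

## Further compounds

F1 | step 7 | methyl (3R)-3-{[tert-butyl(dimethyl)silyl]oxy}butanoate | COC(=O)C[C@@H](C)O[Si](C)(C)C(C)(C)C
F2 | step 7 | (3R)-3-{[tert-butyl(dimethyl)silyl]oxy}butanoic acid | OC(=O)C[C@@H](C)O[Si](C)(C)C(C)(C)C
F3 | step 12 | (2R)-1-[3,5-bis(benzyloxy)phenyl]propan-2-yl (3R)-3-hydroxybutanoate | C[C@@H](O)CC(=O)O[C@H](C)Cc1cc(OCc2ccccc2)cc(OCc2ccccc2)c1
F4 | step 12 | 2,4-bis(benzyloxy)-6-[(2R)-2-{[(3R)-3-{[tert-butyl(dimethyl)silyl]oxy}butanoyl]oxy}propyl]benzoyl chloride | C[C@@H](O[Si](C)(C)C(C)(C)C)CC(=O)O[C@H](C)Cc1cc(OCc2ccccc2)cc(OCc2ccccc2)c1C(=O)Cl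
F5 | step 9 | tert-butyl 2,4-bis(benzyloxy)-6-[(2R)-2-{[(3R)-3-(benzyloxy)butanoyl]oxy}propyl]benzoate | C[C@@H](OCc1ccccc1)CC(=O)O[C@H](C)Cc1cc(OCc2ccccc2)cc(OCc2ccccc2)c1C(=O)OC(C)(C)C
F6 | step 9 | 2,4-bis(benzyloxy)-6-[(2R)-2-{[(3R)-3-(benzyloxy)butanoyl]oxy}propyl]benzoic acid | C[C@@H](OCc1ccccc1)CC(=O)O[C@H](C)Cc1cc(OCc2ccccc2)cc(OCc2ccccc2)c1C(=O)O
F7 | step 9 | (2R)-4-{[(2R)-1-[3,5-bis(benzyloxy)phenyl]propan-2-yl]oxy}-4-oxobutan-2-yl 2,4-bis(benzyloxy)-6-[(2R)-2-{[(3R)-3-(benzyloxy)butanoyl]oxy}propyl]benzoate | C[C@H](Cc1cc(OCc2ccccc2)cc(OCc2ccccc2)c1)OC(=O)C[C@@H](C)OC(=O)c1c(OCc2ccccc2)cc(OCc2ccccc2)cc1C[C@@H](C)OC(=O)C[C@@H](C)OCc1ccccc1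
F8 | step 5 | (2R)-1-[3,5-bis(benzyloxy)phenyl]propan-2-yl acetate | CC(=O)O[C@H](C)Cc1cc(OCc2ccccc2)cc(OCc2ccccc2)c1
F9 | step 5 | (2R)-1-[3,5-bis(benzyloxy)-2-formylphenyl]propan-2-yl acetate | CC(=O)O[C@H](C)Cc1cc(OCc2ccccc2)cc(OCc2ccccc2)c1C=O
F10 | step 5 | 2-[(2R)-2-(acetyloxy)propyl]-4,6-bis(benzyloxy)benzoic acid | CC(=O)O[C@H](C)Cc1cc(OCc2ccccc2)cc(OCc2ccccc2)c1C(=O)O
F11 | step 5 | tert-butyl 2-[(2R)-2-(acetyloxy)propyl]-4,6-bis(benzyloxy)benzoate | CC(=O)O[C@H](C)Cc1cc(OCc2ccccc2)cc(OCc2ccccc2)c1C(=O)OC(C)(C)C
A1 | alternative 1 | (3R)-6,8-bis(benzyloxy)-3-methyl-3,4-dihydro-1H-isochromen-1-one | C[C@@H]1Cc2cc(OCc3ccccc3)cc(OCc3ccccc3)c2C(=O)O1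
A2 | alternative 1 | 2,4-bis(benzyloxy)benzoic acid | OC(=O)c1ccc(OCc2ccccc2)cc1OCc1ccccc1
A3 | alternative 2 | bis-resorcylate with a benzyl ester on ring A and a benzyl ether on unit D | C[C@H](Cc1cc(O)cc(O)c1C(=O)OCc1ccccc1)OC(=O)C[C@@H](C)OC(=O)c1c(O)cc(O)cc1C[C@@H](C)OC(=O)C[C@@H](C)OCc1ccccc1
A4 | alternative 2 | acyclic diynoate tetraester: benzyl (5R)-5-{[(3R)-3-{[(5R)-5-{[(3R)-3-(benzyloxy)butanoyl]oxy}hex-2-ynoyl]oxy}butanoyl]oxy}hex-2-ynoate | C[C@H](CC#CC(=O)OCc1ccccc1)OC(=O)C[C@@H](C)OC(=O)C#CC[C@@H](C)OC(=O)C[C@@H](C)OCc1ccccc1
A5 | alternative 2 | 5,5-dimethyl-1,3-bis(trimethylsilyloxy)cyclohexa-1,3-diene | CC1(C)CC(O[Si](C)(C)C)=CC(O[Si](C)(C)C)=C1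
A6 | alternative 3 | (2R)-4-{[(2R)-1-[3,5-bis(benzyloxy)phenyl]propan-2-yl]oxy}-4-oxobutan-2-yl 2-[(2R)-2-{[tert-butyl(dimethyl)silyl]oxy}propyl]-4,6-dihydroxybenzoate | C[C@H](Cc1cc(OCc2ccccc2)cc(OCc2ccccc2)c1)OC(=O)C[C@@H](C)OC(=O)c1c(O)cc(O)cc1C[C@@H](C)O[Si](C)(C)C(C)(C)C
A7 | alternative 3 | 6-[(6R)-6-{[tert-butyl(dimethyl)silyl]oxy}-2,4-dioxoheptyl]-2,2-dimethyl-4H-1,3-dioxin-4-one | C[C@H](CC(=O)CC(=O)CC1=CC(=O)OC(C)(C)O1)O[Si](C)(C)C(C)(C)C
A8 | alternative 3 | (2R)-1-[3,5-bis(benzyloxy)phenyl]propan-2-yl (3R)-3-hydroxybutanoate | C[C@@H](O)CC(=O)O[C@H](C)Cc1cc(OCc2ccccc2)cc(OCc2ccccc2)c1
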